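The vessel is closed and stirred, and holds a racemate, a single-handed catalyst and a partner.

common to all: partner 92.5 mM; catalyst 19 µM
- north: left-handed substrate 52 mM; right-handed substrate 52 mM; run made earlier
- west: left-handed substrate 81 mM; right-handed substrate 81 mM; run made earlier
- flask: left-handed substrate 37 mM; right-handed substrate 37 mM; time 5.0 d

| run | time / d | left-handed product / % |
|---|---|---|
| north | 0.500 | 46.6 |
| north | 0.833 | 45.3 |
| north | 1.25 | 45.9 |
| north | 2.00 | 45.9 |
| north | 4.00 | 45.7 |
| north | 6.00 | 45.0 |
| west | 1.04 | 34.0 |
| west | 2.08 | 34.0 |
| west | 3.00 | 33.6 |
| west | 4.00 | 34.9 |
| west | 5.00 | 33.8 |
| west | 6.00 | 35.0 |

(each reading ± 0.5 percentage points)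

- catalyst is single-handed; left-handed substrate and right-handed substrate are mirror images of each other, charged as a racemate, each of them at the stated concentration
- the reaction counts as stopped when no species that holds the left-handed substrate and right-handed substrate together changes by six tenths of a point or more over the second half of the time

- which holds at 5.0 d: what has brought the reaction to rest, or that it has not come to rest (forward and back rates have come level / no working catalyst is left / the partner has run out first / it is still moving / all of the left-handed substrate has reacted)
- amount of left-handed product at 5.0 d, in percent of the left-handed substrate and right-handed substrate together charged
- amount of left-handed product if the flask were left three thousand times as long, in percent of the left-handed substrate and right-handed substrate together charged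

Both runs read flat from their first point, 0.500 d in north and 1.04 d in west, so I expect this flask to stand still well before 5.0 d. But what stops them? From north to west the left-handed substrate rises from 52 mM to 81 mM, yet the left-handed product, averaged over the readings, rises from 47.6 mM to 55.4 mM. I read that as one stock shared out, so I take the partner, 92.5 mM in each run, as the limiting reagent.

So I follow the load, c(left-handed substrate)/c(partner), which is 0.562 in north and 0.876 in west. Beside it I put the charge per product, left-handed substrate charged per left-handed product formed: 1.09 and 1.46. The climb of charge per product with load is 1.17, read from two points with their scatter. At this flask's load of 0.400 the line gives 0.903, or 55.4% left-handed product. That is more left-handed product than left-handed substrate charged, so my reckoning needs right-handed substrate turning left-handed on the way.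

The forecast says no working catalyst is left, with 49.2% at the asked time and 49.2% after the long wait: “The catalyst dies just short of full conversion”.

The flask gives: the partner has run out first. Partner stands at 0% of its charge, and left-handed product at 51.2% against my 55.4%, and at 51.2% after the long wait.

    left-handed substrate ⇌ right-handed substrate (k = 0.00150 min⁻¹)
    partner → decomposed reagent (k = 0.00630 min⁻¹)
    partner + catalyst + right-handed substrate → catalyst + right-handed product (k = 17000 M⁻² min⁻¹)
    partner + catalyst + left-handed substrate → catalyst + left-handed product (k = 44000 M⁻² min⁻¹)

In a neighbouring flask, c(partner) drops to 56 mM with the rest held, so the load rises to 0.661. The same climb gives a charge per product of 1.21, or 41.3% left-handed product. That flask gives 39.3%, with partner at 0% of its charge and left-handed substrate at 19.7% of the two substrates charged.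

(The data stem from a simulated flask for an exercise; noise was put on by code.)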